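## Retrosynthetic overview

1. The only ring made is the 19-membered lactam, closed late by intramolecular Cu-mediated N-arylation (C20–N) of a C1 primary enamide onto an aryl bromide; the C7 carbamate and global deprotection follow. The benzene ring is bought.
2. C1–C6 is grafted onto a C7 enal by Brown (Z)-γ-methoxyallylboration (C6–C7, syn), then a domino hydroformylation–Wittig (C3–C4, C2=C3).
3. C8=C9 comes from ozonolysis/Wittig of a C9 vinyl group.
4. Key step: C11–C12 is made by a stereospecific 1,2-metallate shift (lithiation–borylation) of an α-methoxy boronic ester with a lithiated (S)-2-methylbut-3-enyl benzoate. C12 itself is set by a Matteson 1,2-shift and methoxide displacement.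
5. C13–C15 and the arene: Cu-catalysed coupling of an aryl Grignard with (S)-1-bromo-3-chloro-2-methylpropane, Mg/borate, para-bromination.

Assumption: (S)-2-methylbut-3-en-1-ol (12) is bought as the single enantiomer. Carbon labels Cn follow the ansamycin convention (C1 lactam C=O … C15 benzylic CH2, C16–C21 arene with C17–O and C20–N). The sense of the Matteson director ((R,R)-DICHED gives the (1S)-chloride) and of the Ipc reagents (reagent from (+)-Ipc2BOMe attacks the Re face) is taken from the usual mnemonics.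

## Route

Step 1
Reactants: 1 2-bromophenol
Product: 2 1-bromo-2-(methoxymethoxy)benzene
Conditions: MOMCl, iPr2NEt, CH2Cl2, 0 °C→rt
Reagents that add atoms: chloromethyl methyl ether (COCCl)
Why: O-alkylation (MOM protection) gives an aryl acetal that survives Grignard, carbenoid and methoxide chemistry and is removed by mild acid at the end.

Step 2
Reactants: 2 1-bromo-2-(methoxymethoxy)benzene; 3 (S)-1-bromo-3-chloro-2-methylpropane
Product: 5 (R)-1-(3-chloro-2-methylpropyl)-2-(methoxymethoxy)benzene, via aryl Grignard 4 (not isolated)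
Conditions: Mg, THF, 40 °C; then 3, Li2CuCl4 (3 mol%), THF/NMP, 0 °C→rt
Reagents that add atoms: none
Why: Kochi-type Cu-catalysed sp2–sp3 Grignard coupling displaces the primary bromide selectively over the chloride, and the C14 stereocentre comes unchanged from the chiral pool because it is not the reacting carbon.

Step 3
Reactants: 5 (R)-1-(3-chloro-2-methylpropyl)-2-(methoxymethoxy)benzene
Product: 8 (4R,5R)-4,5-dicyclohexyl-2-[(S)-3-[2-(methoxymethoxy)phenyl]-2-methylpropyl]-1,3,2-dioxaborolane, via alkyl Grignard 6 (not isolated), via boronic acid 7 (not isolated)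
Conditions: Mg (I2), THF, 60 °C; B(OMe)3, −78 °C→rt; aq. NH4Cl; (R,R)-DICHED, MgSO4, Et2O, rt
Reagents that add atoms: trimethyl borate (COB(OC)OC); (1R,2R)-1,2-dicyclohexylethane-1,2-diol (O[C@H](C1CCCCC1)[C@H](O)C1CCCCC1)
Why: Borylation of the primary Grignard reagent and esterification with the C2-symmetric diol installs the chiral director for the Matteson homologation.

Step 4
Reactants: 8 (4R,5R)-4,5-dicyclohexyl-2-[(S)-3-[2-(methoxymethoxy)phenyl]-2-methylpropyl]-1,3,2-dioxaborolane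
Product: 9 (4R,5R)-2-[(S)-3-[5-bromo-2-(methoxymethoxy)phenyl]-2-methylpropyl]-4,5-dicyclohexyl-1,3,2-dioxaborolane
Conditions: NBS, MeCN, 0 °C→rt, dark
Reagents that add atoms: N-bromosuccinimide (O=C1CCC(=O)N1Br)
Why: Electrophilic aromatic bromination goes para to the strongly activating OMOM group (the free ortho site is less reactive, and without a radical initiator the alkyl boronate and benzylic C–H are untouched), placing the handle for the later C–N bond.

Step 5
Reactants: 9 (4R,5R)-2-[(S)-3-[5-bromo-2-(methoxymethoxy)phenyl]-2-methylpropyl]-4,5-dicyclohexyl-1,3,2-dioxaborolane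
Product: 11 (4R,5R)-2-[(1R,3R)-4-[5-bromo-2-(methoxymethoxy)phenyl]-1-methoxy-3-methylbutyl]-4,5-dicyclohexyl-1,3,2-dioxaborolane, via chloro boronate 10 (not isolated)
Conditions: CH2Cl2, n-BuLi, THF, −100 °C; 9; ZnCl2, −100 °C→rt; then NaOMe, THF/MeOH, 0 °C→rt
Reagents that add atoms: dichloromethane (ClCCl); sodium methoxide ([Na+].[O-]C)
Why: Matteson homologation, in which the director-controlled, ZnCl2-promoted 1,2-migration of C13 from boron to carbon gives the (1S)-chloride 10, and methoxide then displaces chloride with inversion through a second boron-ate 1,2-shift, setting C12 (S in the target).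

Step 6
Reactants: 12 (S)-2-methylbut-3-en-1-ol
Product: 13 (S)-2-methylbut-3-en-1-yl 2,4,6-triisopropylbenzoate
Conditions: 2,4,6-triisopropylbenzoic acid, PPh3, DIAD, THF, 0 °C→rt
Reagents that add atoms: 2,4,6-triisopropylbenzoic acid (CC(C)c1cc(C(C)C)c(C(=O)O)c(C(C)C)c1)
Why: Mitsunobu esterification of the primary alcohol gives the hindered benzoate that directs α-lithiation and later serves as leaving group; the C10 stereocentre is not involved.

Step 7
Reactants: 13 (S)-2-methylbut-3-en-1-yl 2,4,6-triisopropylbenzoate; 11 (4R,5R)-2-[(1R,3R)-4-[5-bromo-2-(methoxymethoxy)phenyl]-1-methoxy-3-methylbutyl]-4,5-dicyclohexyl-1,3,2-dioxaborolane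
Product: 17 (3S,4R,5S,7R)-8-[5-bromo-2-(methoxymethoxy)phenyl]-5-methoxy-3,7-dimethyloct-1-en-4-ol, via lithiated benzoate 14 (not isolated), via ate complex 15 (not isolated), via secondary boronic ester 16 (not isolated)
Conditions: 13, s-BuLi, (−)-sparteine, Et2O, −78 °C, 5 h; 11, −78 °C, 2 h; MgBr2·OEt2, →35 °C, 12 h; then NaOH, H2O2, THF, 0 °C→rt
Reagents that add atoms: hydrogen peroxide (OO)
Why: Proposed new method: sparteine-directed deprotonation gives the configurationally stable (S)-α-lithio benzoate 14, which is borylated with retention by the hindered α-methoxy secondary boronic ester 11 to the ate complex 15; anti-periplanar 1,2-migration of C12 from boron to carbon (retention at C12, inversion at C11, benzoate leaving, MgBr2-assisted) forges C11–C12 and sets C11 (R) while the C10 methyl comes unchanged from 12, and oxidation with retention gives the 10,11-syn-11,12-anti triad; the closest known reaction type is lithiation–borylation of lithiated primary benzoates or carbamates with pinacol boronic esters, which has not been shown with an α-alkoxy secondary DICHED boronic ester as the migrating terminus.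

Step 8
Reactants: 17 (3S,4R,5S,7R)-8-[5-bromo-2-(methoxymethoxy)phenyl]-5-methoxy-3,7-dimethyloct-1-en-4-ol
Product: 18 triethylsilyl ether of 17 (C11–OTES)
Conditions: TESOTf, 2,6-lutidine, CH2Cl2, −78 °C→0 °C
Reagents that add atoms: triethylsilyl trifluoromethanesulfonate (CC[Si](CC)(CC)OS(=O)(=O)C(F)(F)F)
Why: Silylation of the hindered secondary alcohol masks C11–OH so that C7–OH is later the only free hydroxyl.

Step 9
Reactants: 18 triethylsilyl ether of 17
Product: 20 (2E,4S,5R,6S,8R)-9-[5-bromo-2-(methoxymethoxy)phenyl]-6-methoxy-2,4,8-trimethyl-5-(triethylsilyloxy)non-2-enal, via aldehyde 19 (not isolated)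
Conditions: O3, CH2Cl2, −78 °C (Sudan III); PPh3, →rt; then Ph3P=C(Me)CHO, toluene, 80 °C
Reagents that add atoms: ozone ([O-][O+]=O); 2-(triphenylphosphoranylidene)propanal (CC(C=O)=P(c1ccccc1)(c1ccccc1)c1ccccc1)
Why: Ozonolysis cleaves only the terminal alkene, and the α-chiral aldehyde 19 is trapped in the same pot by the stabilised formyl ylide in an E-selective Wittig reaction, giving the trisubstituted C8=C9 enal without epimerising C10.

Step 10
Reactants: 21 allyl methyl ether; 20 (2E,4S,5R,6S,8R)-9-[5-bromo-2-(methoxymethoxy)phenyl]-6-methoxy-2,4,8-trimethyl-5-(triethylsilyloxy)non-2-enal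
Product: 25 (3S,4S,5E,7S,8R,9S,11R)-12-[5-bromo-2-(methoxymethoxy)phenyl]-3,9-dimethoxy-5,7,11-trimethyl-8-(triethylsilyloxy)dodeca-1,5-dien-4-ol, via (Z)-3-methoxyallyllithium 22 (not isolated), via methoxyallyl-diisopinocampheylborane 23 (not isolated), via borinate adduct 24 (not isolated)
Conditions: 21, s-BuLi, THF, −78 °C; (+)-Ipc2BOMe; BF3·OEt2; 20, −78 °C→rt; then NaOH, H2O2
Reagents that add atoms: none
Why: Brown (Z)-γ-methoxyallylboration through a closed chair transition state gives the 6,7-syn methoxy alcohol by 1,2-addition only, and the Ipc2B reagent from (+)-Ipc2BOMe attacks the Re face of the enal to set C7 (S) and C6 (S).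

Step 11
Reactants: 26 2-bromopropanamide
Product: 28 2-(triphenyl-λ5-phosphanylidene)propanamide, via phosphonium bromide 27 (not isolated)
Conditions: PPh3, toluene, 90 °C; then aq. NaOH, CH2Cl2, 0 °C
Reagents that add atoms: triphenylphosphine (c1ccc(cc1)P(c1ccccc1)c1ccccc1)
Why: SN2 quaternisation of PPh3 by the α-bromo amide followed by deprotonation gives the amide-stabilised ylide (standard Wittig reagent synthesis).

Step 12
Reactants: 25 (3S,4S,5E,7S,8R,9S,11R)-12-[5-bromo-2-(methoxymethoxy)phenyl]-3,9-dimethoxy-5,7,11-trimethyl-8-(triethylsilyloxy)dodeca-1,5-dien-4-ol; 28 2-(triphenyl-λ5-phosphanylidene)propanamide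
Product: 30 (2E,6S,7S,8E,10S,11R,12S,14R)-15-[5-bromo-2-(methoxymethoxy)phenyl]-7-hydroxy-6,12-dimethoxy-2,8,10,14-tetramethyl-11-(triethylsilyloxy)pentadeca-2,8-dienamide, via aldehyde 29 (not isolated)
Conditions: Rh(CO)2(acac) (2 mol%), Xantphos, CO/H2 (1:1, 10 bar), 28, toluene, 70 °C
Reagents that add atoms: carbon monoxide ([C-]#[O+])
Why: Linear-selective Rh-catalysed hydroformylation of the monosubstituted alkene (the branched path is blocked by the allylic methoxy group; trisubstituted alkenes are inert) gives aldehyde 29, in equilibrium with its δ-lactol, which is trapped in the same pot by ylide 28 in an E-selective Wittig olefination (domino hydroformylation–Wittig).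

Step 13
Reactants: 30 (2E,6S,7S,8E,10S,11R,12S,14R)-15-[5-bromo-2-(methoxymethoxy)phenyl]-7-hydroxy-6,12-dimethoxy-2,8,10,14-tetramethyl-11-(triethylsilyloxy)pentadeca-2,8-dienamide
Product: 31 19-membered lactam with free 7-OH and 11-OTES and 17-OMOM (2E,6S,7S,8E,10S,11R,12S,14R)
Conditions: CuI, N,N'-dimethylethylenediamine, K2CO3, toluene (0.005 M), 100 °C
Reagents that add atoms: none
Why: Intramolecular Goldberg (Cu/diamine) N-arylation of the primary enamide by the aryl bromide under high dilution closes the macrolactam, as in related ansamycin macrocyclisations, with the amide N–H coupling in preference to the secondary alcohol.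

Step 14
Reactants: 31 19-membered lactam with free 7-OH
Product: 33 7-O-carbamoyl lactam (11-OTES and 17-OMOM retained), via trichloroacetyl carbamate 32 (not isolated)
Conditions: Cl3CC(O)NCO, CH2Cl2, 0 °C; then K2CO3 (cat.), MeOH, 0 °C→rt
Reagents that add atoms: trichloroacetyl isocyanate (O=C=NC(=O)C(Cl)(Cl)Cl)
Why: The only free hydroxyl (C7) adds to the highly electrophilic acyl isocyanate and mild methanolysis removes the trichloroacetyl group, leaving the primary carbamate (anilide N–H and silyl ether are untouched).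

Step 15
Reactants: 33 7-O-carbamoyl lactam
Product: 34 target (CNP0544610.1)
Conditions: HCl (ca. 1 M, from AcCl in MeOH), MeOH/THF, 0 °C→rt
Reagents that add atoms: none
Why: Acidic methanolysis cleaves the phenolic MOM acetal and the secondary TES ether in one operation without ionising the allylic carbamate.

## Compound list

1 | 2-bromophenol | Oc1ccccc1Br | starting material
2 | 1-bromo-2-(methoxymethoxy)benzene | COCOc1ccccc1Br | intermediate
3 | (S)-1-bromo-3-chloro-2-methylpropane | ClC[C@H](C)CBr | starting material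
4 | [2-(methoxymethoxy)phenyl]magnesium bromide | COCOc1ccccc1[Mg]Br | intermediate
5 | (R)-1-(3-chloro-2-methylpropyl)-2-(methoxymethoxy)benzene | ClC[C@H](C)Cc1ccccc1OCOC | intermediate
6 | [(R)-3-[2-(methoxymethoxy)phenyl]-2-methylpropyl]magnesium chloride | Cl[Mg]C[C@H](C)Cc1ccccc1OCOC | intermediate
7 | [(S)-3-[2-(methoxymethoxy)phenyl]-2-methylpropyl]boronic acid | OB(O)C[C@H](C)Cc1ccccc1OCOC | intermediate
8 | (4R,5R)-4,5-dicyclohexyl-2-[(S)-3-[2-(methoxymethoxy)phenyl]-2-methylpropyl]-1,3,2-dioxaborolane | B1(O[C@H](C2CCCCC2)[C@@H](C2CCCCC2)O1)C[C@H](C)Cc3ccccc3OCOC | intermediate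
9 | (4R,5R)-2-[(S)-3-[5-bromo-2-(methoxymethoxy)phenyl]-2-methylpropyl]-4,5-dicyclohexyl-1,3,2-dioxaborolane | B1(O[C@H](C2CCCCC2)[C@@H](C2CCCCC2)O1)C[C@H](C)Cc3cc(Br)ccc3OCOC | intermediate
10 | (4R,5R)-2-[(1S,3R)-4-[5-bromo-2-(methoxymethoxy)phenyl]-1-chloro-3-methylbutyl]-4,5-dicyclohexyl-1,3,2-dioxaborolane | B1(O[C@H](C2CCCCC2)[C@@H](C2CCCCC2)O1)[C@H](Cl)C[C@H](C)Cc3cc(Br)ccc3OCOC | intermediate
11 | (4R,5R)-2-[(1R,3R)-4-[5-bromo-2-(methoxymethoxy)phenyl]-1-methoxy-3-methylbutyl]-4,5-dicyclohexyl-1,3,2-dioxaborolane | B1(O[C@H](C2CCCCC2)[C@@H](C2CCCCC2)O1)[C@@H](OC)C[C@H](C)Cc3cc(Br)ccc3OCOC | intermediate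
12 | (S)-2-methylbut-3-en-1-ol | C=C[C@H](C)CO | starting material
13 | (S)-2-methylbut-3-en-1-yl 2,4,6-triisopropylbenzoate | C=C[C@H](C)COC(=O)c1c(C(C)C)cc(C(C)C)cc1C(C)C | intermediate
14 | (1S,2S)-1-lithio-2-methylbut-3-en-1-yl 2,4,6-triisopropylbenzoate (sparteine complex) | C=C[C@H](C)[C@H]([Li])OC(=O)c1c(C(C)C)cc(C(C)C)cc1C(C)C | intermediate
15 | lithium boronate (ate) complex: boron of 11 bonded to the carbinyl carbon of 14 with retention | [Li+].C=C[C@H](C)[C@@H](OC(=O)c1c(C(C)C)cc(C(C)C)cc1C(C)C)[B-]2(O[C@H](C3CCCCC3)[C@@H](C3CCCCC3)O2)[C@@H](OC)C[C@H](C)Cc4cc(Br)ccc4OCOC | intermediate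
16 | (4R,5R)-2-[(3R,4R,5S,7R)-8-[5-bromo-2-(methoxymethoxy)phenyl]-5-methoxy-3,7-dimethyloct-1-en-4-yl]-4,5-dicyclohexyl-1,3,2-dioxaborolane (C11–B; same spatial arrangement as 17) | C=C[C@H](C)[C@@H](B1O[C@H](C2CCCCC2)[C@@H](C2CCCCC2)O1)[C@@H](OC)C[C@H](C)Cc3cc(Br)ccc3OCOC | intermediate
17 | (3S,4R,5S,7R)-8-[5-bromo-2-(methoxymethoxy)phenyl]-5-methoxy-3,7-dimethyloct-1-en-4-ol | C=C[C@H](C)[C@@H](O)[C@@H](OC)C[C@H](C)Cc1cc(Br)ccc1OCOC | intermediate
18 | [(3S,4R,5S,7R)-8-[5-bromo-2-(methoxymethoxy)phenyl]-5-methoxy-3,7-dimethyloct-1-en-4-yl]oxy-triethylsilane | C=C[C@H](C)[C@@H](O[Si](CC)(CC)CC)[C@@H](OC)C[C@H](C)Cc1cc(Br)ccc1OCOC | intermediate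
19 | (2R,3R,4S,6R)-7-[5-bromo-2-(methoxymethoxy)phenyl]-4-methoxy-2,6-dimethyl-3-(triethylsilyloxy)heptanal | O=C[C@H](C)[C@@H](O[Si](CC)(CC)CC)[C@@H](OC)C[C@H](C)Cc1cc(Br)ccc1OCOC | intermediate
20 | (2E,4S,5R,6S,8R)-9-[5-bromo-2-(methoxymethoxy)phenyl]-6-methoxy-2,4,8-trimethyl-5-(triethylsilyloxy)non-2-enal | O=C/C(C)=C/[C@H](C)[C@@H](O[Si](CC)(CC)CC)[C@@H](OC)C[C@H](C)Cc1cc(Br)ccc1OCOC | intermediate
21 | allyl methyl ether (3-methoxyprop-1-ene) | C=CCOC | starting material
22 | (Z)-(3-methoxyallyl)lithium | [Li]C/C=C\OC | intermediate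
23 | [(Z)-3-methoxyallyl]bis(isopinocampheyl)borane, Ipc groups as in (+)-Ipc2BOMe | CO/C=C\CB([C@H]1C[C@H]2C[C@@H]([C@@H]1C)C2(C)C)[C@H]1C[C@H]2C[C@@H]([C@@H]1C)C2(C)C | intermediate
24 | diisopinocampheylborinate (C7–O–BIpc2) of 25 | C=C[C@H](OC)[C@@H](OB([C@H]1C[C@H]2C[C@@H]([C@@H]1C)C2(C)C)[C@H]1C[C@H]2C[C@@H]([C@@H]1C)C2(C)C)/C(C)=C/[C@H](C)[C@@H](O[Si](CC)(CC)CC)[C@@H](OC)C[C@H](C)Cc1cc(Br)ccc1OCOC | intermediate
25 | (3S,4S,5E,7S,8R,9S,11R)-12-[5-bromo-2-(methoxymethoxy)phenyl]-3,9-dimethoxy-5,7,11-trimethyl-8-(triethylsilyloxy)dodeca-1,5-dien-4-ol | C=C[C@H](OC)[C@@H](O)/C(C)=C/[C@H](C)[C@@H](O[Si](CC)(CC)CC)[C@@H](OC)C[C@H](C)Cc1cc(Br)ccc1OCOC | intermediate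
26 | 2-bromopropanamide (racemic) | CC(Br)C(N)=O | starting material
27 | (1-amino-1-oxopropan-2-yl)triphenylphosphonium bromide | CC(C(N)=O)[P+](c1ccccc1)(c1ccccc1)c1ccccc1.[Br-] | intermediate
28 | 2-(triphenyl-λ5-phosphanylidene)propanamide | CC(C(N)=O)=P(c1ccccc1)(c1ccccc1)c1ccccc1 | intermediate
29 | (4S,5S,6E,8S,9R,10S,12R)-13-[5-bromo-2-(methoxymethoxy)phenyl]-5-hydroxy-4,10-dimethoxy-6,8,12-trimethyl-9-(triethylsilyloxy)tridec-6-enal (equilibrates with its δ-lactol) | O=CCC[C@H](OC)[C@@H](O)/C(C)=C/[C@H](C)[C@@H](O[Si](CC)(CC)CC)[C@@H](OC)C[C@H](C)Cc1cc(Br)ccc1OCOC | intermediate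
30 | (2E,6S,7S,8E,10S,11R,12S,14R)-15-[5-bromo-2-(methoxymethoxy)phenyl]-7-hydroxy-6,12-dimethoxy-2,8,10,14-tetramethyl-11-(triethylsilyloxy)pentadeca-2,8-dienamide | NC(=O)/C(C)=C/CC[C@H](OC)[C@@H](O)/C(C)=C/[C@H](C)[C@@H](O[Si](CC)(CC)CC)[C@@H](OC)C[C@H](C)Cc1cc(Br)ccc1OCOC | intermediate
31 | 19-membered lactam (2E,6S,7S,8E,10S,11R,12S,14R): 7-OH free, 11-OTES, 17-OMOM | CO[C@H]1C[C@H](C)Cc2cc(ccc2OCOC)NC(=O)/C(C)=C/CC[C@H](OC)[C@@H](O)/C(C)=C/[C@H](C)[C@H]1O[Si](CC)(CC)CC | intermediate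
32 | 7-O-(trichloroacetylcarbamoyl) derivative of 31 | CO[C@H]1C[C@H](C)Cc2cc(ccc2OCOC)NC(=O)/C(C)=C/CC[C@H](OC)[C@@H](OC(=O)NC(=O)C(Cl)(Cl)Cl)/C(C)=C/[C@H](C)[C@H]1O[Si](CC)(CC)CC | intermediate
33 | 7-O-carbamoyl lactam with 11-OTES and 17-OMOM | CO[C@H]1C[C@H](C)Cc2cc(ccc2OCOC)NC(=O)/C(C)=C/CC[C@H](OC)[C@@H](OC(N)=O)/C(C)=C/[C@H](C)[C@H]1O[Si](CC)(CC)CC | intermediate
34 | CNP0544610.1 (6S,7S,10S,11R,12S,14R; 2E,8E) | CO[C@H]1C[C@H](C)Cc2cc(ccc2O)NC(=O)/C(C)=C/CC[C@H](OC)[C@@H](OC(N)=O)/C(C)=C/[C@H](C)[C@H]1O | target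

## Step count and risk

Total steps: 15. Longest linear sequence: 13 (steps 1–5, 7–10, 12–15, from 2-bromophenol).

Three steps most likely to fail:

1. Step 7 (proposed new lithiation–borylation). Risks are slow ate formation or migration with the hindered α-methoxy boronate, and Li/Br exchange at the aryl bromide. The fallback uses known chemistry, sets out from 11 and returns at 17. A second Matteson homologation of 11 (LiCHCl2, ZnCl2, THF, −100 °C→rt) gives the α-chloro-β-methoxy boronic ester F1. Buffered oxidation (H2O2, NaHCO3, THF/H2O, 0 °C) releases (2S,4R)-5-[5-bromo-2-(methoxymethoxy)phenyl]-2-methoxy-4-methylpentanal F2. Brown (Z)-crotylboration of F2 (reagent from (+)-Ipc2BOMe, cis-2-butene, KOtBu/n-BuLi, BF3·OEt2; THF, −78 °C) gives the crotylation borinate F3, and NaOH/H2O2 work-up gives 17. Reagent control and the Cornforth/Felkin preference of the α-methoxy aldehyde are matched for 10,11-syn-11,12-anti.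

2. Step 12 (domino hydroformylation–Wittig with the amide ylide on a lactol-forming substrate). The fallback sets out from 25 and returns at 30. Hydroformylation alone (same Rh/Xantphos conditions, no ylide) is stopped at the δ-lactol F4. Wittig opening with the commercial ester ylide Ph3P=C(Me)CO2Et (toluene, 80 °C) gives the ethyl (E)-enoate F5. Aminolysis with Me2AlNH2 (AlMe3, NH4Cl, CH2Cl2, 40 °C) then gives 30, so the amide is made from the ester instead of being carried by the ylide.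

3. Step 13 (Cu-mediated macrocyclisation with free C7–OH). The fallback sets out from 25 and returns at 31, closing the ring at the acyl–N bond instead. Domino hydroformylation–Wittig of 25 with Ph3P=C(Me)CO2Me (via aldehyde 29) gives the methyl (E)-enoate F6. Cu-catalysed amination of the aryl bromide (CuI, L-proline, K2CO3, aq. NH3, DMSO, 60 °C) gives the aniline methyl ester F7. Saponification (LiOH, THF/MeOH/H2O) gives the amino acid F8. Macrolactamisation (BOP-Cl, iPr2NEt, toluene, 85 °C, high dilution), the closure used in earlier ansamycin syntheses, gives 31.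

## Further compounds

F1 | step 7 | (4R,5R)-2-[(1S,2S,4R)-5-[5-bromo-2-(methoxymethoxy)phenyl]-1-chloro-2-methoxy-4-methylpentyl]-4,5-dicyclohexyl-1,3,2-dioxaborolane | B1(O[C@H](C2CCCCC2)[C@@H](C2CCCCC2)O1)[C@H](Cl)[C@@H](OC)C[C@H](C)Cc3cc(Br)ccc3OCOC
F2 | step 7 | (2S,4R)-5-[5-bromo-2-(methoxymethoxy)phenyl]-2-methoxy-4-methylpentanal | O=C[C@@H](OC)C[C@H](C)Cc1cc(Br)ccc1OCOC
F3 | step 7 | diisopinocampheylborinate (C11–O–BIpc2) of 17 | C=C[C@H](C)[C@@H](OB([C@H]1C[C@H]2C[C@@H]([C@@H]1C)C2(C)C)[C@H]1C[C@H]2C[C@@H]([C@@H]1C)C2(C)C)[C@@H](OC)C[C@H](C)Cc1cc(Br)ccc1OCOC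
F4 | step 12 | δ-lactol of 29 (5-methoxy-6-substituted tetrahydropyran-2-ol, anomer mixture) | OC1CC[C@H](OC)[C@@H](O1)/C(C)=C/[C@H](C)[C@@H](O[Si](CC)(CC)CC)[C@@H](OC)C[C@H](C)Cc1cc(Br)ccc1OCOC
F5 | step 12 | ethyl (2E,6S,7S,8E,10S,11R,12S,14R)-15-[5-bromo-2-(methoxymethoxy)phenyl]-7-hydroxy-6,12-dimethoxy-2,8,10,14-tetramethyl-11-(triethylsilyloxy)pentadeca-2,8-dienoate | CCOC(=O)/C(C)=C/CC[C@H](OC)[C@@H](O)/C(C)=C/[C@H](C)[C@@H](O[Si](CC)(CC)CC)[C@@H](OC)C[C@H](C)Cc1cc(Br)ccc1OCOC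
F6 | step 13 | methyl ester analogue of F5 (aryl bromide) | COC(=O)/C(C)=C/CC[C@H](OC)[C@@H](O)/C(C)=C/[C@H](C)[C@@H](O[Si](CC)(CC)CC)[C@@H](OC)C[C@H](C)Cc1cc(Br)ccc1OCOC
F7 | step 13 | methyl ester with 5-amino-2-(methoxymethoxy)phenyl group (aniline) | COC(=O)/C(C)=C/CC[C@H](OC)[C@@H](O)/C(C)=C/[C@H](C)[C@@H](O[Si](CC)(CC)CC)[C@@H](OC)C[C@H](C)Cc1cc(N)ccc1OCOC
F8 | step 13 | seco amino acid (aniline, C1 carboxylic acid) | OC(=O)/C(C)=C/CC[C@H](OC)[C@@H](O)/C(C)=C/[C@H](C)[C@@H](O[Si](CC)(CC)CC)[C@@H](OC)C[C@H](C)Cc1cc(N)ccc1OCOC
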